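**Retrosynthetic overview**

1. Glaucolide A ⇐ Shi epoxidation of the (E)-C4=C5 olefin as the last step. Before that, the C8 methacrylate, the C10/C13 acetates and the butenolide (oxidative lactonisation of a C6‑OH/C12‑OH Z‑enediol) are placed on the finished ten-membered ring.
2. Ten-membered carbocycle ⇐ twelve-membered β‑keto lactone by Pd(0) decarboxylative allylation with ring contraction (C2–C3 formed, CO2 expelled). Enabling feature: the γ,δ‑unsaturated ketone C1(=O)–C2–C3–C4=C5 of the ten-membered ring; C10 is fully substituted, so only C2 can become the enolate, and C4=C5 (the later epoxide) is the allyl unit.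
3. Twelve-membered lactone ⇐ acylketene macrolactonisation of a seco tert‑butyl β‑keto ester (Claisen condensation at C1).
4. Seco chain ⇐ C3–C5 alkenyl iodide (from propargyl alcohol) + C6/C7/C11–C13 bromobutenolide (from dihydroxyacetone; the ring fixes the tetrasubstituted alkene geometry) + C8–C10/C1 thioester (Cu–bis(oxazoline) pyruvate aldol sets C10); two CBS reductions set C6 and C8.
5. Ring order: 12‑membered lactone → 10‑membered carbocycle → butenolide → epoxide.

Key step: step 18

Remark (numbering): germacrane numbering of the target is used for all intermediates (ring C1–C10; C11–C13 on C7; C14 on C10; C15 on C4); the ester carbon lost as CO2 in step 18 is called C16.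
Remark (assumption): the sense of induction of the two CBS catalysts, the Cu(II)–bis(oxazoline) catalyst and the Shi ketone is assigned from the accepted models; the enantiomeric catalyst would be taken if an assignment proved wrong.
Remark (descriptor): C6 keeps one spatial arrangement throughout; it is R in the intermediates and S in the target only because the CIP ranking of C5 and C7 changes on epoxidation.
Remark: 1 is bought as its dimer and written as the monomer.

**Step 1**
Reactants: 1 1,3-dihydroxyacetone; 2 ethyl (triphenylphosphoranylidene)acetate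
Product: 4 4-(hydroxymethyl)furan-2(5H)-one, via hydroxy ester 3 (not isolated)
Conditions: CH2Cl2, rt, 16 h
Reagents that add atoms: none
Why: Wittig olefination of the symmetric ketone followed by spontaneous lactonisation should give the butenolide, whose ring fixes C12 cis to C6 across the future C7=C11 bond.

**Step 2**
Reactants: 4 4-(hydroxymethyl)furan-2(5H)-one
Product: 5 4-[(tert-butyldiphenylsilyloxy)methyl]furan-2(5H)-one
Conditions: TBDPSCl, imidazole, DMF, 0 °C → rt
Reagents that add atoms: tert-butyl(chloro)diphenylsilane CC(C)(C)[Si](Cl)(c1ccccc1)c1ccccc1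
Why: Standard silylation of the primary alcohol (C13–OH) gives a robust ether that is carried to step 22.

**Step 3**
Reactants: 5 4-[(tert-butyldiphenylsilyloxy)methyl]furan-2(5H)-one
Product: 7 3-bromo-4-[(tert-butyldiphenylsilyloxy)methyl]furan-2(5H)-one, via dibromide 6 (not isolated)
Conditions: Br2, CH2Cl2, 0 °C → rt; then Et3N, 0 °C
Reagents that add atoms: bromine BrBr
Why: Bromine addition to the butenolide alkene and dehydrobromination through the acidic α‑hydrogen (α‑bromination of an enoate) should place bromine on C7.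

**Step 4**
Reactants: 7 3-bromo-4-[(tert-butyldiphenylsilyloxy)methyl]furan-2(5H)-one
Product: 9 (Z)-2-bromo-N-methoxy-N-methyl-3-[(tert-butyldiphenylsilyloxy)methyl]-4-(triethylsilyloxy)but-2-enamide, via hydroxy amide 8 (not isolated)
Conditions: MeNH(OMe)·HCl, AlMe3, CH2Cl2, 0 °C → rt; then TESCl, imidazole, DMF, 0 °C
Reagents that add atoms: N,O-dimethylhydroxylamine hydrochloride CNOC.Cl; chlorotriethylsilane CC[Si](Cl)(CC)CC
Why: Weinreb aminolysis of the lactone with the aluminium amide opens the ring with retention of the alkene geometry, and immediate silylation of the liberated C12–OH prevents relactonisation.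

**Step 5**
Reactants: 10 prop-2-yn-1-ol
Product: 12 (E)-3-iodo-2-methylprop-2-en-1-ol, via alkenylalane 11 (not isolated)
Conditions: Me3Al (3 equiv), Cp2ZrCl2 (0.25 equiv), CH2Cl2, 0 °C → rt; then I2, THF, −30 → 0 °C
Reagents that add atoms: trimethylaluminium C[Al](C)C; iodine II
Why: Negishi zirconium-catalysed syn‑carboalumination and iodinolysis with retention should give only the E‑alkenyl iodide (C3–C5 with C15).

**Step 6**
Reactants: 12 (E)-3-iodo-2-methylprop-2-en-1-ol
Product: 13 (E)-1-iodo-3-(4-methoxybenzyloxy)-2-methylprop-1-ene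
Conditions: NaH, PMBCl, Bu4NI (cat.), THF, 0 °C → rt
Reagents that add atoms: 4-methoxybenzyl chloride COc1ccc(CCl)cc1
Why: Williamson etherification gives a C3–O protecting group that survives organolithium chemistry and is removed oxidatively in step 16.

**Step 7**
Reactants: 13 (E)-1-iodo-3-(4-methoxybenzyloxy)-2-methylprop-1-ene; 9 (Z)-2-bromo-N-methoxy-N-methyl-3-[(tert-butyldiphenylsilyloxy)methyl]-4-(triethylsilyloxy)but-2-enamide
Product: 15 (2E,5Z)-5-bromo-6-[(tert-butyldiphenylsilyloxy)methyl]-1-(4-methoxybenzyloxy)-2-methyl-7-(triethylsilyloxy)hepta-2,5-dien-4-one, via alkenyllithium 14 (not isolated)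
Conditions: 13, t-BuLi (2.1 equiv), Et2O, −78 °C; then 9, −78 → −40 °C
Reagents that add atoms: none
Why: Iodine–lithium exchange with retention of geometry and Weinreb ketone synthesis (stable chelate, no over-addition) should join C5 to C6.

**Step 8**
Reactants: 15 (2E,5Z)-5-bromo-6-[(tert-butyldiphenylsilyloxy)methyl]-1-(4-methoxybenzyloxy)-2-methyl-7-(triethylsilyloxy)hepta-2,5-dien-4-one
Product: 16 (2E,4R,5Z)-5-bromo-6-[(tert-butyldiphenylsilyloxy)methyl]-1-(4-methoxybenzyloxy)-2-methyl-7-(triethylsilyloxy)hepta-2,5-dien-4-ol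
Conditions: (S)-Me-CBS (0.5 equiv), catecholborane, toluene, −78 °C
Reagents that add atoms: none
Why: Corey–Bakshi–Shibata reduction in which the α‑bromo tetrasubstituted alkenyl group acts as the large substituent should set C6 (R here, the arrangement of C6 in the target) under catalyst control.

**Step 9**
Reactants: 16 (2E,4R,5Z)-5-bromo-6-[(tert-butyldiphenylsilyloxy)methyl]-1-(4-methoxybenzyloxy)-2-methyl-7-(triethylsilyloxy)hepta-2,5-dien-4-ol
Product: 17 (2E,4R,5Z)-5-bromo-6-[(tert-butyldiphenylsilyloxy)methyl]-1-(4-methoxybenzyloxy)-2-methyl-4,7-bis(triethylsilyloxy)hepta-2,5-diene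
Conditions: TESOTf, 2,6-lutidine, CH2Cl2, −78 °C
Reagents that add atoms: triethylsilyl triflate CC[Si](CC)(CC)OS(=O)(=O)C(F)(F)F
Why: Silylation of the hindered secondary alcohol under non-ionising basic conditions protects C6–O as an ether that cannot be ionised by palladium later.

**Step 10**
Reactants: 18 S-ethyl thioacetate
Product: 19 1-(ethylthio)-1-(trimethylsilyloxy)ethene
Conditions: LDA, THF, −78 °C; then TMSCl
Reagents that add atoms: chlorotrimethylsilane C[Si](C)(C)Cl
Why: O‑silylation of the thioester lithium enolate gives the silyl ketene thioacetal needed for the Mukaiyama aldol.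

**Step 11**
Reactants: 19 1-(ethylthio)-1-(trimethylsilyloxy)ethene; 20 methyl pyruvate
Product: 22 methyl (R)-4-(ethylthio)-2-hydroxy-2-methyl-4-oxobutanoate, via trimethylsilyl ether 21 (not isolated)
Conditions: [Cu((R,R)-t-Bu-box)](OTf)2 (10 mol%), THF, −78 °C; then 1 M HCl
Reagents that add atoms: none
Why: Cu(II)–bis(oxazoline)-catalysed enantioselective Mukaiyama aldol to the chelated pyruvate should create the C10 tertiary carbinol (R) with catalyst control of the ketone face.

**Step 12**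
Reactants: 22 methyl (R)-4-(ethylthio)-2-hydroxy-2-methyl-4-oxobutanoate
Product: 23 methyl (R)-4-(ethylthio)-2-methyl-4-oxo-2-(triethylsilyloxy)butanoate
Conditions: TESOTf, 2,6-lutidine, CH2Cl2, 0 °C
Reagents that add atoms: triethylsilyl triflate CC[Si](CC)(CC)OS(=O)(=O)C(F)(F)F
Why: Silyl triflate silylation is the standard way to protect a tertiary alcohol (C10–O).

**Step 13**
Reactants: 17 (2E,4R,5Z)-5-bromo-6-[(tert-butyldiphenylsilyloxy)methyl]-1-(4-methoxybenzyloxy)-2-methyl-4,7-bis(triethylsilyloxy)hepta-2,5-diene; 23 methyl (R)-4-(ethylthio)-2-methyl-4-oxo-2-(triethylsilyloxy)butanoate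
Product: 26 C8-keto seco methyl ester [4E; 6R; 10R; 3-OPMB; 6-OTES; 10-OTES; 12-OTES; 13-OTBDPS], via vinyllithium 24 (not isolated), via vinylzinc chloride 25 (not isolated)
Conditions: 17, t-BuLi (2.1 equiv), Et2O, −78 °C; ZnCl2, THF, −78 → 0 °C; then 23, PdCl2(PPh3)2 (5 mol%), toluene, rt
Reagents that add atoms: none
Why: Bromine–lithium exchange, transmetalation to zinc and Fukuyama thioester coupling should form C7–C8 as a ketone, the organozinc leaving the methyl ester untouched.

**Step 14**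
Reactants: 26 C8-keto seco methyl ester [4E; 6R; 10R; 3-OPMB; 6-OTES; 10-OTES; 12-OTES; 13-OTBDPS]
Product: 28 seco methyl ester [4E; 6R; 8S; 10R; 3-OPMB; 6-OTES; 8-OTES; 10-OTES; 12-OTES; 13-OTBDPS], via hydroxy ester 27 (not isolated)
Conditions: (R)-Me-CBS (0.5 equiv), catecholborane, toluene, −78 °C; then crude, TESOTf, 2,6-lutidine, CH2Cl2, −78 °C
Reagents that add atoms: triethylsilyl triflate CC[Si](CC)(CC)OS(=O)(=O)C(F)(F)F
Why: Corey–Bakshi–Shibata reduction with the tetrasubstituted alkenyl group as the large substituent should give (8S), and immediate silylation stops γ‑lactonisation onto the C1 ester.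

**Step 15**
Reactants: 28 seco methyl ester [4E; 6R; 8S; 10R; 3-OPMB; 6-OTES; 8-OTES; 10-OTES; 12-OTES; 13-OTBDPS]; 29 tert-butyl acetate
Product: 31 seco tert-butyl β-keto ester [C1 ketone; C2H2; CO2tBu; 3-OPMB; silyl ethers as in 28], via lithium enolate 30 (not isolated)
Conditions: 29, LDA, THF, −78 °C (4 equiv of enolate); then 28, −78 → 0 °C; aq. NH4Cl
Reagents that add atoms: none
Why: Crossed Claisen condensation on an ester that has no α‑hydrogen and is activated by its α‑oxygen should give the β‑keto ester, which is held as its enolate until work-up.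

**Step 16**
Reactants: 31 seco tert-butyl β-keto ester [C1 ketone; C2H2; CO2tBu; 3-OPMB; silyl ethers as in 28]
Product: 32 seco tert-butyl β-keto ester with free C3-OH [silyl ethers as in 28]
Conditions: DDQ, CH2Cl2–pH 7 buffer, 0 °C
Reagents that add atoms: none
Why: Oxidative cleavage of the 4‑methoxybenzyl ether is orthogonal to all silyl ethers and frees the primary allylic alcohol.

**Step 17**
Reactants: 32 seco tert-butyl β-keto ester with free C3-OH [silyl ethers as in 28]
Product: 34 twelve-membered β-keto lactone [ring C1–C2–C16(=O)–O–C3…C10; 4E; 6R; 8S; 10R; 6-OTES; 8-OTES; 10-OTES; 12-OTES; 13-OTBDPS], via acylketene 33 (not isolated)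
Conditions: toluene, 110 °C, syringe-pump addition, final 0.5 mM
Reagents that add atoms: none
Why: Thermolysis of the tert‑butyl β‑keto ester should give an acylketene that is trapped by the only free hydroxyl (C3–OH), an acylketene macrolactonisation of the kind used for 10- to 16‑membered β‑keto lactones.

**Step 18**
Reactants: 34 twelve-membered β-keto lactone [ring C1–C2–C16(=O)–O–C3…C10; 4E; 6R; 8S; 10R; 6-OTES; 8-OTES; 10-OTES; 12-OTES; 13-OTBDPS]
Product: 35 ten-membered ketone [(4E,6R,8S,10R)-1-oxogermacra-4,7(11)-diene; 6-OTES; 8-OTES; 10-OTES; 12-OTES; 13-OTBDPS]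
Conditions: Pd(PPh3)4 (10 mol%), THF, 2 mM, 25 → 45 °C
Reagents that add atoms: none
Why: Proposed new method: Pd(0) should add oxidatively to the allylic C3–O bond of the twelve-membered β‑keto lactone to give a π‑allyl(C3–C5)palladium β‑keto carboxylate, which loses CO2 to a C1/C2 enolate that is regiodefined because C10 bears no hydrogen; C2 then bonds to the unsubstituted allyl terminus C3, so the ring shrinks by the two expelled atoms (C16 and its oxygen) to the ten-membered carbocycle. The closest known reactions are the decarboxylative Tsuji–Trost (Carroll-type) allylation of acyclic allyl β‑keto esters and palladium-catalysed macrocyclising allylic alkylations; here both partners stay tethered through C5–C10, so C–C bond formation is intramolecular by construction. The ten-membered ring is closed by attack at the primary π‑allyl terminus (C2–C3, linear mode); attack at C5 would give the eight-membered branched isomer and is disfavoured by the neighbouring C6–OTES centre, and O‑allylation is reversible under Pd(0). No new stereocentre is formed (C2 and C3 are CH2); the stereochemical element is the E geometry of C4=C5, carried over from the E‑allylic ester through the syn‑π‑allyl complex. The step needs C‑ over O‑allylation, C3 over C5 attack, retention of the E geometry and ring closure faster than protonation or β‑hydride loss; these are secured by the absence of any acidic O–H or C–H (all hydroxyls silylated, the butenolide held back as its diol), by the palladium-bound ion pair and by high dilution.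

**Step 19**
Reactants: 35 ten-membered ketone [(4E,6R,8S,10R)-1-oxogermacra-4,7(11)-diene; 6-OTES; 8-OTES; 10-OTES; 12-OTES; 13-OTBDPS]
Product: 36 tetraol [(4E,6R,8S,10R)-6,8,10,12-tetrahydroxy-13-(tert-butyldiphenylsilyloxy)germacra-4,7(11)-dien-1-one]
Conditions: HF·pyridine, pyridine, THF, 0 °C → rt
Reagents that add atoms: none
Why: Buffered fluoride desilylation should remove the four triethylsilyl ethers while the primary tert‑butyldiphenylsilyl ether survives.

**Step 20**
Reactants: 36 tetraol [(4E,6R,8S,10R)-6,8,10,12-tetrahydroxy-13-(tert-butyldiphenylsilyloxy)germacra-4,7(11)-dien-1-one]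
Product: 38 butenolide [(4E,6R,8S,10R)-8,10-dihydroxy-1-oxo-13-(tert-butyldiphenylsilyloxy)germacra-4,7(11)-dien-12,6-olide], via lactol 37 (not isolated)
Conditions: TEMPO (0.2 equiv), PhI(OAc)2 (2.5 equiv), CH2Cl2, rt
Reagents that add atoms: none
Why: Oxoammonium oxidation is selective for the primary allylic C12–OH, the aldehyde is captured by the cis C6–OH as a lactol and oxidised on (oxidative lactonisation of a Z‑2‑ene‑1,4‑diol), so the lactone can only close to C6.

**Step 21**
Reactants: 38 butenolide [(4E,6R,8S,10R)-8,10-dihydroxy-1-oxo-13-(tert-butyldiphenylsilyloxy)germacra-4,7(11)-dien-12,6-olide]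
Product: 39 8-O-methacrylate [(4E,6R,8S,10R)-10-hydroxy-8-methacryloyloxy-1-oxo-13-(tert-butyldiphenylsilyloxy)germacra-4,7(11)-dien-12,6-olide]
Conditions: methacrylic anhydride, Et3N, DMAP (cat.), CH2Cl2, 0 °C → rt
Reagents that add atoms: methacrylic anhydride C=C(C)C(=O)OC(=O)C(C)=C
Why: DMAP-catalysed acylation should esterify the secondary C8–OH (also draining any C8–O/C1 hemiketal through its open form) and leave the tertiary C10–OH untouched.

**Step 22**
Reactants: 39 8-O-methacrylate [(4E,6R,8S,10R)-10-hydroxy-8-methacryloyloxy-1-oxo-13-(tert-butyldiphenylsilyloxy)germacra-4,7(11)-dien-12,6-olide]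
Product: 40 diol [(4E,6R,8S,10R)-10,13-dihydroxy-8-methacryloyloxy-1-oxogermacra-4,7(11)-dien-12,6-olide]
Conditions: HF·pyridine, THF, rt, 24 h
Reagents that add atoms: none
Why: Acidic fluoride cleaves the remaining silyl ether without the basic conditions that would endanger the butenolide and the methacrylate.

**Step 23**
Reactants: 40 diol [(4E,6R,8S,10R)-10,13-dihydroxy-8-methacryloyloxy-1-oxogermacra-4,7(11)-dien-12,6-olide]
Product: 41 4,5-deoxyglaucolide A [(4E,6R,8S,10R)-10,13-diacetoxy-8-methacryloyloxy-1-oxogermacra-4,7(11)-dien-12,6-olide]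
Conditions: Ac2O, DMAP, pyridine, CH2Cl2, rt → 40 °C
Reagents that add atoms: acetic anhydride CC(=O)OC(C)=O
Why: Nucleophile-catalysed acetylation should esterify the primary C13–OH at once and the tertiary α‑ketol C10–OH on prolonged reaction, without Lewis acid that could ionise the doubly allylic C6–O bond.

**Step 24**
Reactants: 41 4,5-deoxyglaucolide A [(4E,6R,8S,10R)-10,13-diacetoxy-8-methacryloyloxy-1-oxogermacra-4,7(11)-dien-12,6-olide]
Product: 42 glaucolide A
Conditions: D-fructose-derived Shi ketone (0.3 equiv), Oxone, K2CO3, Bu4NHSO4, MeCN–dimethoxymethane–aq. borate buffer, 0 °C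
Reagents that add atoms: Oxone (potassium peroxymonosulfate) [K+].[O-]S(=O)(=O)OO
Why: Shi epoxidation: the chiral dioxirane should react only with the electron-rich E‑trisubstituted C4=C5 (not with the butenolide or methacrylate alkenes), and its spiro transition state should deliver oxygen to the face that gives the (4R,5R) trans-epoxide.

**Compound list**

1 | 1,3-dihydroxyacetone | OCC(=O)CO | starting material
2 | ethyl (triphenylphosphoranylidene)acetate | CCOC(=O)C=P(c1ccccc1)(c1ccccc1)c1ccccc1 | starting material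
3 | ethyl 4-hydroxy-3-(hydroxymethyl)but-2-enoate | CCOC(=O)C=C(CO)CO | intermediate
4 | 4-(hydroxymethyl)furan-2(5H)-one | O=C1OCC(CO)=C1 | intermediate
5 | 4-[(tert-butyldiphenylsilyloxy)methyl]furan-2(5H)-one | O=C1OCC(CO[Si](c2ccccc2)(c2ccccc2)C(C)(C)C)=C1 | intermediate
6 | 3,4-dibromo-4-[(tert-butyldiphenylsilyloxy)methyl]dihydrofuran-2(3H)-one | O=C1OCC(Br)(CO[Si](c2ccccc2)(c2ccccc2)C(C)(C)C)C1Br | intermediate
7 | 3-bromo-4-[(tert-butyldiphenylsilyloxy)methyl]furan-2(5H)-one | O=C1OCC(CO[Si](c2ccccc2)(c2ccccc2)C(C)(C)C)=C1Br | intermediate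
8 | (Z)-2-bromo-4-hydroxy-N-methoxy-N-methyl-3-[(tert-butyldiphenylsilyloxy)methyl]but-2-enamide | CON(C)C(=O)/C(Br)=C(\CO)CO[Si](c1ccccc1)(c1ccccc1)C(C)(C)C | intermediate
9 | (Z)-2-bromo-N-methoxy-N-methyl-3-[(tert-butyldiphenylsilyloxy)methyl]-4-(triethylsilyloxy)but-2-enamide | CON(C)C(=O)/C(Br)=C(\CO[Si](CC)(CC)CC)CO[Si](c1ccccc1)(c1ccccc1)C(C)(C)C | intermediate
10 | prop-2-yn-1-ol | C#CCO | starting material
11 | (E)-alkenylalane (dimethylaluminium alkoxide of 3-(dimethylaluminio)-2-methylprop-2-en-1-ol) | C[Al](C)OC/C(C)=C/[Al](C)C | intermediate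
12 | (E)-3-iodo-2-methylprop-2-en-1-ol | OC/C(C)=C/I | intermediate
13 | (E)-1-iodo-3-(4-methoxybenzyloxy)-2-methylprop-1-ene | COc1ccc(COC/C(C)=C/I)cc1 | intermediate
14 | (E)-3-(4-methoxybenzyloxy)-2-methylprop-1-enyllithium | COc1ccc(COC/C(C)=C/[Li])cc1 | intermediate
15 | (2E,5Z)-5-bromo-6-[(tert-butyldiphenylsilyloxy)methyl]-1-(4-methoxybenzyloxy)-2-methyl-7-(triethylsilyloxy)hepta-2,5-dien-4-one | COc1ccc(COC/C(C)=C/C(=O)/C(Br)=C(\CO[Si](CC)(CC)CC)CO[Si](c2ccccc2)(c2ccccc2)C(C)(C)C)cc1 | intermediate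
16 | (2E,4R,5Z)-5-bromo-6-[(tert-butyldiphenylsilyloxy)methyl]-1-(4-methoxybenzyloxy)-2-methyl-7-(triethylsilyloxy)hepta-2,5-dien-4-ol | COc1ccc(COC/C(C)=C/[C@@H](O)/C(Br)=C(\CO[Si](CC)(CC)CC)CO[Si](c2ccccc2)(c2ccccc2)C(C)(C)C)cc1 | intermediate
17 | (2E,4R,5Z)-5-bromo-6-[(tert-butyldiphenylsilyloxy)methyl]-1-(4-methoxybenzyloxy)-2-methyl-4,7-bis(triethylsilyloxy)hepta-2,5-diene | COc1ccc(COC/C(C)=C/[C@@H](O[Si](CC)(CC)CC)/C(Br)=C(\CO[Si](CC)(CC)CC)CO[Si](c2ccccc2)(c2ccccc2)C(C)(C)C)cc1 | intermediate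
18 | S-ethyl thioacetate | CCSC(C)=O | starting material
19 | 1-(ethylthio)-1-(trimethylsilyloxy)ethene | C=C(SCC)O[Si](C)(C)C | intermediate
20 | methyl pyruvate | COC(=O)C(C)=O | starting material
21 | methyl (R)-4-(ethylthio)-2-methyl-4-oxo-2-(trimethylsilyloxy)butanoate | CCSC(=O)C[C@@](C)(O[Si](C)(C)C)C(=O)OC | intermediate
22 | methyl (R)-4-(ethylthio)-2-hydroxy-2-methyl-4-oxobutanoate | CCSC(=O)C[C@@](C)(O)C(=O)OC | intermediate
23 | methyl (R)-4-(ethylthio)-2-methyl-4-oxo-2-(triethylsilyloxy)butanoate | CCSC(=O)C[C@@](C)(O[Si](CC)(CC)CC)C(=O)OC | intermediate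
24 | C7 vinyllithium from 17 | COc1ccc(COC/C(C)=C/[C@@H](O[Si](CC)(CC)CC)/C([Li])=C(\CO[Si](CC)(CC)CC)CO[Si](c2ccccc2)(c2ccccc2)C(C)(C)C)cc1 | intermediate
25 | C7 vinylzinc chloride from 17 | COc1ccc(COC/C(C)=C/[C@@H](O[Si](CC)(CC)CC)/C([Zn]Cl)=C(\CO[Si](CC)(CC)CC)CO[Si](c2ccccc2)(c2ccccc2)C(C)(C)C)cc1 | intermediate
26 | C8-keto seco methyl ester [4E; 6R; 10R; 3-OPMB; 6-OTES; 10-OTES; 12-OTES; 13-OTBDPS] | COc1ccc(COC/C(C)=C/[C@@H](O[Si](CC)(CC)CC)/C(C(=O)C[C@@](C)(O[Si](CC)(CC)CC)C(=O)OC)=C(\CO[Si](CC)(CC)CC)CO[Si](c2ccccc2)(c2ccccc2)C(C)(C)C)cc1 | intermediate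
27 | (8S)-hydroxy seco methyl ester [4E; 6R; 8S; 10R; 8-OH] | COc1ccc(COC/C(C)=C/[C@@H](O[Si](CC)(CC)CC)/C([C@@H](O)C[C@@](C)(O[Si](CC)(CC)CC)C(=O)OC)=C(\CO[Si](CC)(CC)CC)CO[Si](c2ccccc2)(c2ccccc2)C(C)(C)C)cc1 | intermediate
28 | seco methyl ester [4E; 6R; 8S; 10R; 3-OPMB; 6-OTES; 8-OTES; 10-OTES; 12-OTES; 13-OTBDPS] | COc1ccc(COC/C(C)=C/[C@@H](O[Si](CC)(CC)CC)/C([C@@H](O[Si](CC)(CC)CC)C[C@@](C)(O[Si](CC)(CC)CC)C(=O)OC)=C(\CO[Si](CC)(CC)CC)CO[Si](c2ccccc2)(c2ccccc2)C(C)(C)C)cc1 | intermediate
29 | tert-butyl acetate | CC(=O)OC(C)(C)C | starting material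
30 | lithium enolate of tert-butyl acetate | C=C(O[Li])OC(C)(C)C | intermediate
31 | seco tert-butyl β-keto ester [C1 ketone; C2H2; CO2tBu; 3-OPMB; silyl ethers as in 28] | COc1ccc(COC/C(C)=C/[C@@H](O[Si](CC)(CC)CC)/C([C@@H](O[Si](CC)(CC)CC)C[C@@](C)(O[Si](CC)(CC)CC)C(=O)CC(=O)OC(C)(C)C)=C(\CO[Si](CC)(CC)CC)CO[Si](c2ccccc2)(c2ccccc2)C(C)(C)C)cc1 | intermediate
32 | seco tert-butyl β-keto ester with free C3-OH [silyl ethers as in 28] | OC/C(C)=C/[C@@H](O[Si](CC)(CC)CC)/C([C@@H](O[Si](CC)(CC)CC)C[C@@](C)(O[Si](CC)(CC)CC)C(=O)CC(=O)OC(C)(C)C)=C(\CO[Si](CC)(CC)CC)CO[Si](c1ccccc1)(c1ccccc1)C(C)(C)C | intermediate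
33 | seco acylketene (C1 ketone; C2H=C16=O) with free C3-OH | OC/C(C)=C/[C@@H](O[Si](CC)(CC)CC)/C([C@@H](O[Si](CC)(CC)CC)C[C@@](C)(O[Si](CC)(CC)CC)C(=O)C=C=O)=C(\CO[Si](CC)(CC)CC)CO[Si](c1ccccc1)(c1ccccc1)C(C)(C)C | intermediate
34 | twelve-membered β-keto lactone [ring C1–C2–C16(=O)–O–C3…C10; 4E; 6R; 8S; 10R; 6-OTES; 8-OTES; 10-OTES; 12-OTES; 13-OTBDPS] | O1C/C(C)=C/[C@@H](O[Si](CC)(CC)CC)/C(=C(\CO[Si](CC)(CC)CC)CO[Si](c2ccccc2)(c2ccccc2)C(C)(C)C)[C@@H](O[Si](CC)(CC)CC)C[C@@](C)(O[Si](CC)(CC)CC)C(=O)CC1=O | intermediate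
35 | ten-membered ketone [(4E,6R,8S,10R)-1-oxogermacra-4,7(11)-diene; 6-OTES; 8-OTES; 10-OTES; 12-OTES; 13-OTBDPS] | O=C1CC/C(C)=C/[C@@H](O[Si](CC)(CC)CC)/C(=C(\CO[Si](CC)(CC)CC)CO[Si](c2ccccc2)(c2ccccc2)C(C)(C)C)[C@@H](O[Si](CC)(CC)CC)C[C@@]1(C)O[Si](CC)(CC)CC | intermediate
36 | tetraol [(4E,6R,8S,10R)-6,8,10,12-tetrahydroxy-13-(tert-butyldiphenylsilyloxy)germacra-4,7(11)-dien-1-one] | O=C1CC/C(C)=C/[C@@H](O)/C(=C(\CO)CO[Si](c2ccccc2)(c2ccccc2)C(C)(C)C)[C@@H](O)C[C@@]1(C)O | intermediate
37 | lactol (12-hydroxy-12,6-epoxy; C12 epimers) | O=C1CC/C(C)=C/[C@H]2OC(O)C(CO[Si](c3ccccc3)(c3ccccc3)C(C)(C)C)=C2[C@@H](O)C[C@@]1(C)O | intermediate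
38 | butenolide [(4E,6R,8S,10R)-8,10-dihydroxy-1-oxo-13-(tert-butyldiphenylsilyloxy)germacra-4,7(11)-dien-12,6-olide] | O=C1CC/C(C)=C/[C@H]2OC(=O)C(CO[Si](c3ccccc3)(c3ccccc3)C(C)(C)C)=C2[C@@H](O)C[C@@]1(C)O | intermediate
39 | 8-O-methacrylate [(4E,6R,8S,10R)-10-hydroxy-8-methacryloyloxy-1-oxo-13-(tert-butyldiphenylsilyloxy)germacra-4,7(11)-dien-12,6-olide] | O=C1CC/C(C)=C/[C@H]2OC(=O)C(CO[Si](c3ccccc3)(c3ccccc3)C(C)(C)C)=C2[C@@H](OC(=O)C(C)=C)C[C@@]1(C)O | intermediate
40 | diol [(4E,6R,8S,10R)-10,13-dihydroxy-8-methacryloyloxy-1-oxogermacra-4,7(11)-dien-12,6-olide] | O=C1CC/C(C)=C/[C@H]2OC(=O)C(CO)=C2[C@@H](OC(=O)C(C)=C)C[C@@]1(C)O | intermediate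
41 | 4,5-deoxyglaucolide A [(4E,6R,8S,10R)-10,13-diacetoxy-8-methacryloyloxy-1-oxogermacra-4,7(11)-dien-12,6-olide] | O=C1CC/C(C)=C/[C@H]2OC(=O)C(COC(C)=O)=C2[C@@H](OC(=O)C(C)=C)C[C@@]1(C)OC(C)=O | intermediate
42 | glaucolide A (4R,5R,6S,8S,10R) | C=C(C)C(=O)O[C@H]1C[C@@](C)(OC(C)=O)C(=O)CC[C@@]2(C)O[C@@H]2[C@H]2OC(=O)C(COC(C)=O)=C12 | target

**Totals**

Total step count: 24. Longest linear sequence: 19 steps (from 1: steps 1–4, 7–9, 13–24).

**Steps most likely to fail**

1. Step 18 (ring-contracting decarboxylative allylation). The palladium-bound enolate/π‑allyl pair may be lost by protonation or β‑hydride elimination before the ten-membered ring closes. It may also attack the wrong allyl terminus, oligomerise, or lose the E geometry through syn–anti isomerisation of the π‑allyl complex. Fallback with known chemistry, from 32 back to 35: the allylic alcohol of 32 is converted (CBr4, PPh3, 2,6‑lutidine, CH2Cl2, 0 °C) into the seco allylic bromide F1. F1 is closed by intramolecular C‑alkylation of its β‑keto ester (Cs2CO3, MeCN, high dilution, rt), the classical base-mediated closure of germacrane rings from E‑allylic halides, to the ten-membered tert‑butyl β‑keto ester F2. Thermal dealkoxycarbonylation of F2 (wet DMSO, 130 °C, via the acylketene and the β‑keto acid) then gives 35. This fallback replaces the ring contraction by a direct ring closure and is held in reserve only.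

2. Step 24 (epoxidation). Oxygen delivery may occur to the wrong face of C4=C5 if the ring conformation overrides the catalyst, and the acetates may partly hydrolyse in the basic buffer. Fallback from 41 back to 42: NBS in aqueous THF (0 °C) should give, by anti addition with water at the tertiary C4, the bromohydrin F3. This is useful exactly when electrophiles prefer the face that the dioxirane also prefers. Closure of F3 with Ag2O in DMF, with inversion at C5, then places the epoxide oxygen on the opposite face and gives 42 under neutral conditions.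

3. Step 13 (ketone synthesis). Transmetalation and coupling of the hindered tetrasubstituted alkenylzinc may be slow, so that silyl migration to carbon or protonation of the vinyl metal competes. Fallback from 23 and 24 back to 26: thioester 23 is reduced (Et3SiH, Pd/C, acetone, rt; Fukuyama reduction) to the aldehyde F4. Vinyllithium 24, made from 17 as before, is added to F4 at −78 °C, which should give the C8 carbinol F5 as a mixture of C8 epimers. Dess–Martin oxidation of F5 gives 26, and the configuration at C8 is then set as planned in step 14.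

**Further compounds**

F1 | step 18 | seco allylic bromide (C3-Br) of 32 | BrC/C(C)=C/[C@@H](O[Si](CC)(CC)CC)/C([C@@H](O[Si](CC)(CC)CC)C[C@@](C)(O[Si](CC)(CC)CC)C(=O)CC(=O)OC(C)(C)C)=C(\CO[Si](CC)(CC)CC)CO[Si](c1ccccc1)(c1ccccc1)C(C)(C)C
F2 | step 18 | ten-membered tert-butyl β-keto ester (CO2tBu on C2; C2 epimers) | O=C1C(C(=O)OC(C)(C)C)C/C(C)=C/[C@@H](O[Si](CC)(CC)CC)/C(=C(\CO[Si](CC)(CC)CC)CO[Si](c2ccccc2)(c2ccccc2)C(C)(C)C)[C@@H](O[Si](CC)(CC)CC)C[C@@]1(C)O[Si](CC)(CC)CC
F3 | step 24 | (4R,5S)-5-bromo-4-hydroxy bromohydrin of 41 | C=C(C)C(=O)O[C@H]1C[C@@](C)(OC(C)=O)C(=O)CC[C@@](C)(O)[C@@H](Br)[C@H]2OC(=O)C(COC(C)=O)=C12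
F4 | step 13 | methyl (R)-2-methyl-4-oxo-2-(triethylsilyloxy)butanoate | O=CC[C@@](C)(O[Si](CC)(CC)CC)C(=O)OC
F5 | step 13 | C8 carbinol corresponding to 26 (C8 epimers) | COc1ccc(COC/C(C)=C/[C@@H](O[Si](CC)(CC)CC)/C(C(O)C[C@@](C)(O[Si](CC)(CC)CC)C(=O)OC)=C(\CO[Si](CC)(CC)CC)CO[Si](c2ccccc2)(c2ccccc2)C(C)(C)C)cc1
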